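The route joins two (2S)-flavonoid halves in a formal [3+2] union: a metalated flavan-4-ol adds to the C8″ carbonyl of a 2H-chromene-5,8-quinone and the freed phenol then closes the ketal at C8a″. The dihydropyran ring of that quinone (O1″, C2″, C3″, C4″, C4a″, C8a″) is first built one atom smaller, as the tetrahydrofuran of an ortho-spirodienone; acid then shifts C4″ from C8a″ to C4a″ (dienone–phenol rearrangement) and so expands it to the chroman, leaving the C2″ stereocentre untouched. The step exploits that O1″ sits on C8a″ directly beside oxygenated C8″: the guaiacol hydroxyl that drives the dearomatising spiro-etherification becomes the C8″ carbonyl.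

Key step: step 4

Remark: the dearomatised flavonoid unit is numbered O1″–C8a″ (phenyl on C2″) and the flavan-4-ol unit O1–C8a (C6 is its only aromatic CH); the 2H-chromene-5,8-quinone is assumed to keep its C2″ configuration at or below room temperature in aprotic media.

Step 1
Reactants: 1 2-hydroxy-3-methoxybenzaldehyde (o-vanillin); 2 acetophenone
Product: 3 (E)-3-(2-hydroxy-3-methoxyphenyl)-1-phenylprop-2-en-1-one
Conditions: KOH, EtOH–H2O, 25 °C; then aq. HCl to pH 6
Reagents that add atoms: none
Why: Claisen–Schmidt condensation: the acetophenone enolate adds to the non-enolisable aldehyde and E1cB loss of water gives the conjugated (E)-enone, no stereocentre being formed.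

Step 2
Reactants: 3 (E)-3-(2-hydroxy-3-methoxyphenyl)-1-phenylprop-2-en-1-one
Product: 4 (S)-2-(3-hydroxy-3-phenylpropyl)-6-methoxyphenol
Conditions: RuCl(p-cymene)[(S,S)-TsDPEN] (1 mol %), HCO2H–Et3N (5:2), EtOAc, 40 °C
Reagents that add atoms: none
Why: Noyori asymmetric transfer hydrogenation reduces the enone C=C by conjugate hydride delivery and then the resulting aryl ketone through the outer-sphere, CH–π-organised transition state of the (S,S)-TsDPEN ruthenium hydride, which should set the carbinol carbon (the future C2″) as S.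

Step 3
Reactants: 4 (S)-2-(3-hydroxy-3-phenylpropyl)-6-methoxyphenol
Product: 5 (2S)-7-methoxy-2-phenyl-1-oxaspiro[4.5]deca-7,9-dien-6-one (both epimers at spiro carbon C5; used without storage)
Conditions: PhI(OAc)2, (CF3)2CHOH, 0 °C
Reagents that add atoms: none
Why: Dearomatising oxidation of the phenol by trivalent iodine gives a phenoxenium-type intermediate that the tethered secondary alcohol should trap at the alkyl-bearing ortho carbon by 5-exo spiro-etherification in the non-nucleophilic fluoroalcohol, the new spiro centre forming as an inconsequential epimer pair because it becomes sp2 again in step 4.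

Step 4
Reactants: 5 (2S)-7-methoxy-2-phenyl-1-oxaspiro[4.5]deca-7,9-dien-6-one
Product: 6 (S)-7-methoxy-2-phenylchroman-8-ol
Conditions: BF3·OEt2 (0.3 equiv), CH2Cl2, −40 to 0 °C
Reagents that add atoms: none
Why: Coordination of BF3 to the C6 carbonyl of the linearly conjugated dienone places positive charge at C10, the unsubstituted ring carbon next to the spiro centre; the tetrahydrofuran methylene C4 then migrates from C5 to C10, leaving an oxocarbenium ion at C5 stabilised by O1, and loss of the C10 proton rearomatises the ring. The closest known reaction type is the dienone–phenol rearrangement of spiro-fused cyclohexadienones with ring enlargement. The six-membered ring (O1″, C2″, C3″, C4″, C4a″, C8a″ of the target) is therefore not closed by an exo or endo cyclisation but arises from the five-membered spiro ether by a suprafacial 1,2-alkyl (Wagner–Meerwein) shift. No stereocentre is created: the C2 carbinol carbon set in step 2 takes no part and is retained, and the epimeric spiro centre is erased. The step needs carbon rather than oxygen to migrate and needs migration towards C10 rather than C6; only carbon migration leaves an oxygen-stabilised cation, and only the shift to C10 lets the ring aromatise.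

Step 5
Reactants: 6 (S)-7-methoxy-2-phenylchroman-8-ol
Product: 7 (S)-7-methoxy-2-phenylchromane-5,8-dione
Conditions: Co(salen) (10 mol %), O2 (1 atm), DMF, 25 °C
Reagents that add atoms: dioxygen, O=O
Why: Co(salen)-mediated aerobic oxidation of a 2,6-dioxygenated phenol proceeds through the phenoxyl radical, which is oxygenated at the free para position (C5) to give the para-quinone, the remote C2 stereocentre being untouched.

Step 6
Reactants: 7 (S)-7-methoxy-2-phenylchromane-5,8-dione
Product: 9 (S)-7-methoxy-2-phenyl-2H-chromene-5,8-dione, via chromene hydroquinone 8 (not isolated)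
Conditions: Et3N (0.2 equiv), CH2Cl2, 25 °C, evaporate; then Ag2O, MgSO4, Et2O, 0 °C (recovered 7 recycled)
Reagents that add atoms: none
Why: Amine-catalysed γ-deprotonation at C4 gives an ortho-quinone methide whose 1,5-hydrogen shift from C3 aromatises it to chromene hydroquinone 8 (the alkylquinone-to-chromenol redox isomerisation), and after removal of the base Ag2O reoxidises 8 to the quinone without touching C2.

Step 7
Reactants: 10 1,2,3,5-tetramethoxybenzene
Product: 11 1-(2-hydroxy-3,4,6-trimethoxyphenyl)ethan-1-one
Conditions: AcCl, AlCl3, Et2O, 0 to 25 °C; then H2O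
Reagents that add atoms: acetyl chloride, CC(=O)Cl
Why: Friedel–Crafts acylation at one of the two equivalent free positions is followed by AlCl3-mediated cleavage of the chelated ortho methyl ether that is buttressed by a second methoxy group, which gives the 2-hydroxy ketone.

Step 8
Reactants: 11 1-(2-hydroxy-3,4,6-trimethoxyphenyl)ethan-1-one
Product: 13 5,7,8-trimethoxy-4H-chromen-4-one, via enaminone 12 (not isolated)
Conditions: Me2NCH(OMe)2, toluene, 100 °C; then AcOH, 100 °C
Reagents that add atoms: N,N-dimethylformamide dimethyl acetal, COC(OC)N(C)C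
Why: Condensation of the methyl ketone with the amide acetal gives enaminone 12, and acid-promoted conjugate addition of the ortho hydroxyl followed by loss of dimethylamine closes the chromone (enaminone route to chromones).

Step 9
Reactants: 13 5,7,8-trimethoxy-4H-chromen-4-one; 14 phenylboronic acid
Product: 15 (S)-5,7,8-trimethoxy-2-phenylchroman-4-one
Conditions: Pd(O2CCF3)2 (5 mol %), (R)-t-BuPyOx (6 mol %), NH4PF6, H2O, ClCH2CH2Cl, 60 °C
Reagents that add atoms: none
Why: Palladium-catalysed asymmetric conjugate addition of the arylboronic acid (transmetalation, enantiofacial carbopalladation of the chromone C2=C3 bond, protonolysis) should set C2 as S under control of the (R)-configured pyridine–oxazoline ligand.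

Step 10
Reactants: 15 (S)-5,7,8-trimethoxy-2-phenylchroman-4-one
Product: 16 (S)-5-hydroxy-7,8-dimethoxy-2-phenylchroman-4-one
Conditions: BCl3, CH2Cl2, −78 to 0 °C; then H2O
Reagents that add atoms: none
Why: BCl3 forms a six-membered chelate between the C4 carbonyl and the peri 5-methoxy group and cleaves only that methyl ether, while the non-basic, low-temperature conditions avoid retro-oxa-Michael opening and so keep C2 intact.

Step 11
Reactants: 16 (S)-5-hydroxy-7,8-dimethoxy-2-phenylchroman-4-one
Product: 18 (2S,4R)-7,8-dimethoxy-2-phenylchromane-4,5-diol, via trimethylsilyl ether 17 (not isolated)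
Conditions: (Me3Si)2NH, cat. Me3SiCl, THF, 60 °C, evaporate; (S)-2-methyl-CBS-oxazaborolidine (20 mol %), BH3·SMe2, THF, −20 °C; then MeOH, K2CO3
Reagents that add atoms: none
Why: Transient O-silylation prevents intramolecular hydride delivery from an aryloxyborane, and in the Corey–Bakshi–Shibata reduction the (S)-oxazaborolidine–borane complex binds the carbonyl anti to the aryl group and delivers hydride to the face that gives the 4R alcohol (2,4-trans), reagent control being expected to override the substrate's preference for the cis isomer.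

Step 12
Reactants: 18 (2S,4R)-7,8-dimethoxy-2-phenylchromane-4,5-diol
Product: 19 (2S,4R)-4,5-O-isopropylidene-7,8-dimethoxy-2-phenylchromane-4,5-diol (acetonide)
Conditions: 2-methoxypropene, pyridinium p-toluenesulfonate (cat.), CH2Cl2, 0 °C
Reagents that add atoms: 2-methoxypropene, COC(C)=C
Why: Acid-catalysed acetalisation of the phenol–benzylic alcohol pair closes the six-membered 1,3-dioxine, which masks both hydroxyl groups and turns O5 into an ortho-directing acetal oxygen without affecting C2 or C4.

Step 13
Reactants: 19 acetonide of (2S,4R)-7,8-dimethoxy-2-phenylchromane-4,5-diol; 9 (S)-7-methoxy-2-phenyl-2H-chromene-5,8-dione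
Product: 22 (2S,8S)-8-hydroxy-7-methoxy-2-phenyl-8-[C6-aryl of acetonide 19]-2H-chromen-5(8H)-one, via aryllithium 20 (not isolated), via arylcerium dichloride 21 (not isolated)
Conditions: n-BuLi, THF, 0 °C; CeCl3, −78 °C; then 9, THF, −78 °C; H2O
Reagents that add atoms: none
Why: Directed ortho-metalation removes the only aromatic hydrogen of the flavan ring (C6, between the acetal oxygen and the 7-methoxy group), transmetalation to cerium suppresses electron transfer and deprotonation, and 1,2-addition to the more electrophilic C8″ carbonyl of 9 (flanked by two alkoxy-bearing carbons, whereas C5″=O is a doubly vinylogous ester) anti to the C2″ phenyl group of the puckered pyran should set C8″ as S by 1,4-induction.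

Step 14
Reactants: 22 (2S,8S)-8-hydroxy-7-methoxy-2-phenyl-8-[C6-aryl of acetonide 19]-2H-chromen-5(8H)-one
Product: 23 (2S,8S)-7,8-dimethoxy-2-phenyl-8-[C6-aryl of acetonide 19]-2H-chromen-5(8H)-one
Conditions: NaH, MeI, THF–DMF, 0 °C
Reagents that add atoms: iodomethane, CI
Why: Williamson etherification of the tertiary alkoxide with iodomethane installs the C8″ methoxy group without touching a stereocentre.

Step 15
Reactants: 23 (2S,8S)-7,8-dimethoxy-2-phenyl-8-[C6-aryl of acetonide 19]-2H-chromen-5(8H)-one
Product: 25 6″-demethoxyneocalycopterone, via phenol diol 24 (not isolated)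
Conditions: AcOH–THF–H2O (3:1:1), 40 °C
Reagents that add atoms: none
Why: Aqueous acid hydrolyses the acetonide, the freed C5 phenol adds in a 5-exo conjugate addition to C8a″ (the β-carbon of the vinylogous ester, activated by protonation of the C5″ carbonyl) from the only face its tether to C8″ allows, which sets the cis-fused, anomerically stabilised ketal centre C8a″ as S, and γ-protonation of the resulting dienol at C3″ moves the double bond into conjugation as C4a″=C4″.

Compound list
1 | 2-hydroxy-3-methoxybenzaldehyde (o-vanillin) | COc1cccc(C=O)c1O | starting material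
2 | acetophenone | CC(=O)c1ccccc1 | starting material
3 | (E)-3-(2-hydroxy-3-methoxyphenyl)-1-phenylprop-2-en-1-one | COc1cccc(/C=C/C(=O)c2ccccc2)c1O | intermediate
4 | (S)-2-(3-hydroxy-3-phenylpropyl)-6-methoxyphenol | COc1cccc(CC[C@H](O)c2ccccc2)c1O | intermediate
5 | (2S)-7-methoxy-2-phenyl-1-oxaspiro[4.5]deca-7,9-dien-6-one (epimers at C5) | COC1=CC=CC2(CC[C@@H](c3ccccc3)O2)C1=O | intermediate
6 | (S)-7-methoxy-2-phenylchroman-8-ol | COc1ccc2c(c1O)O[C@H](c1ccccc1)CC2 | intermediate
7 | (S)-7-methoxy-2-phenylchromane-5,8-dione | COC1=CC(=O)C2=C(C1=O)O[C@H](c1ccccc1)CC2 | intermediate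
8 | (S)-7-methoxy-2-phenyl-2H-chromene-5,8-diol (not isolated) | COc1cc(O)c2c(c1O)O[C@H](c1ccccc1)C=C2 | intermediate
9 | (S)-7-methoxy-2-phenyl-2H-chromene-5,8-dione | COC1=CC(=O)C2=C(C1=O)O[C@H](c1ccccc1)C=C2 | intermediate
10 | 1,2,3,5-tetramethoxybenzene | COc1cc(OC)c(OC)c(OC)c1 | starting material
11 | 1-(2-hydroxy-3,4,6-trimethoxyphenyl)ethan-1-one | CC(=O)c1c(O)c(OC)c(OC)cc1OC | intermediate
12 | (E)-3-(dimethylamino)-1-(2-hydroxy-3,4,6-trimethoxyphenyl)prop-2-en-1-one (not isolated) | CN(C)/C=C/C(=O)c1c(O)c(OC)c(OC)cc1OC | intermediate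
13 | 5,7,8-trimethoxy-4H-chromen-4-one | COc1cc(OC)c2c(=O)ccoc2c1OC | intermediate
14 | phenylboronic acid | OB(O)c1ccccc1 | starting material
15 | (S)-5,7,8-trimethoxy-2-phenylchroman-4-one | COc1cc(OC)c2c(c1OC)O[C@H](c1ccccc1)CC2=O | intermediate
16 | (S)-5-hydroxy-7,8-dimethoxy-2-phenylchroman-4-one | COc1cc(O)c2c(c1OC)O[C@H](c1ccccc1)CC2=O | intermediate
17 | (S)-7,8-dimethoxy-2-phenyl-5-(trimethylsilyloxy)chroman-4-one (not isolated) | COc1cc(O[Si](C)(C)C)c2c(c1OC)O[C@H](c1ccccc1)CC2=O | intermediate
18 | (2S,4R)-7,8-dimethoxy-2-phenylchromane-4,5-diol | COc1cc(O)c2c(c1OC)O[C@H](c1ccccc1)C[C@H]2O | intermediate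
19 | (2S,4R)-4,5-O-isopropylidene-7,8-dimethoxy-2-phenylchromane-4,5-diol | COc1cc2c3c(c1OC)O[C@H](c1ccccc1)C[C@H]3OC(C)(C)O2 | intermediate
20 | C6-lithio derivative of 19 (not isolated) | COc1c([Li])c2c3c(c1OC)O[C@H](c1ccccc1)C[C@H]3OC(C)(C)O2 | intermediate
21 | C6-dichlorocerio derivative of 19 (not isolated) | COc1c([Ce](Cl)Cl)c2c3c(c1OC)O[C@H](c1ccccc1)C[C@H]3OC(C)(C)O2 | intermediate
22 | (2S,8S)-8-hydroxy-7-methoxy-2-phenyl-8-[C6-aryl of 19]-2H-chromen-5(8H)-one | COC1=CC(=O)C2=C(O[C@H](c3ccccc3)C=C2)[C@]1(O)c1c(OC)c(OC)c2O[C@H](c3ccccc3)C[C@H]3OC(C)(C)Oc1c23 | intermediate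
23 | (2S,8S)-7,8-dimethoxy-2-phenyl-8-[C6-aryl of 19]-2H-chromen-5(8H)-one | COC1=CC(=O)C2=C(O[C@H](c3ccccc3)C=C2)[C@]1(OC)c1c(OC)c(OC)c2O[C@H](c3ccccc3)C[C@H]3OC(C)(C)Oc1c23 | intermediate
24 | acetonide-free phenol diol of 23 (not isolated) | COC1=CC(=O)C2=C(O[C@H](c3ccccc3)C=C2)[C@]1(OC)c1c(OC)c(OC)c2O[C@H](c3ccccc3)C[C@@H](O)c2c1O | intermediate
25 | 6″-demethoxyneocalycopterone | COC1=CC(=O)C2=CC[C@@H](c3ccccc3)O[C@]23Oc2c4c(c(OC)c(OC)c2[C@]13OC)O[C@H](c1ccccc1)C[C@H]4O | target

Total step count: 15. Longest linear sequence: 9 steps (steps 1–6, then 13–15; the other branch, steps 7–12 then 13–15, is equally long).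

Steps most likely to fail

Step 13. What may go wrong: electron transfer from the aryl metal to the quinone or deprotonation of 9 at C2″ in place of carbonyl addition, and weak discrimination between the two faces of C8″ because the directing phenyl group is four atoms away. Fallback: form the same two bonds under thermodynamic control from a free phenol. Setting out from diol 18, exhaustive silylation (t-BuMe2SiOTf, 2,6-lutidine) would give the bis(silyl) ether F1, and selective methanolysis of the aryl silyl ether (K2CO3, MeOH) the phenol 4-O-silyl ether F2. With quinone 9 and catalytic Sc(OTf)3 (CH2Cl2, 0 °C), a reversible Friedel–Crafts hydroxyalkylation at the C8″ carbonyl, ketalisation at C8a″ and enol-to-enone tautomerisation should funnel to the cis-fused, anomerically stabilised tertiary alcohol F3. O-Methylation (MeOTf, 2,6-di-tert-butylpyridine) to the methyl ether F4 and desilylation (Bu4NF, THF) come back to the route at 25.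

Step 3. What may go wrong: capture of the oxidised phenol at its free para position, or intermolecular coupling, instead of ortho spiro-etherification. Fallback: block the para position with a group that is lost when the quinone is made. Setting out from 4, NBS (MeCN, 0 °C) would give the para-bromophenol F5; PhI(OAc)2 in (CF3)2CHOH would give the bromo spirodienone F6, and BF3·OEt2 would rearrange it to the bromochromanol F7. Oxidation with (NH4)2Ce(NO3)6 in aqueous MeCN then replaces bromide by oxygen and rejoins the route at quinone 7.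

Step 15. What may go wrong: ionisation of the benzylic C4–O bond of the flavan-4-ol, or of the allylic C2″–O1″ bond, under acid before the ketal has closed, with loss of configuration or elimination. Fallback: a fluoride-labile mask so that the last step runs under buffered, weakly basic conditions. Setting out from diol 18, t-Bu2Si(OTf)2 and 2,6-lutidine would give the cyclic silylene F8. Lithiation (s-BuLi, TMEDA, −78 °C), transmetalation to cerium and addition to 9 as in step 13 would give the tertiary alcohol F9, which would be methylated (NaH, MeI) to the methyl ether F10. Bu4NF buffered with AcOH then removes the silylene and the liberated phenoxide closes the ketal by conjugate addition, returning at 25.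

Further compounds
F1 | step 13 | (2S,4R)-4,5-bis(tert-butyldimethylsilyloxy)-7,8-dimethoxy-2-phenylchromane | COc1cc(O[Si](C)(C)C(C)(C)C)c2c(c1OC)O[C@H](c1ccccc1)C[C@H]2O[Si](C)(C)C(C)(C)C
F2 | step 13 | (2S,4R)-4-(tert-butyldimethylsilyloxy)-7,8-dimethoxy-2-phenylchroman-5-ol | COc1cc(O)c2c(c1OC)O[C@H](c1ccccc1)C[C@H]2O[Si](C)(C)C(C)(C)C
F3 | step 13 | 8″-O-demethyl 4-O-(tert-butyldimethylsilyl) derivative of 25 (tertiary alcohol at C8″) | COC1=CC(=O)C2=CC[C@@H](c3ccccc3)O[C@]23Oc2c4c(c(OC)c(OC)c2[C@]13O)O[C@H](c1ccccc1)C[C@H]4O[Si](C)(C)C(C)(C)C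
F4 | step 13 | 4-O-(tert-butyldimethylsilyl) ether of 25 | COC1=CC(=O)C2=CC[C@@H](c3ccccc3)O[C@]23Oc2c4c(c(OC)c(OC)c2[C@]13OC)O[C@H](c1ccccc1)C[C@H]4O[Si](C)(C)C(C)(C)C
F5 | step 3 | (S)-4-bromo-2-(3-hydroxy-3-phenylpropyl)-6-methoxyphenol | COc1cc(Br)cc(CC[C@H](O)c2ccccc2)c1O
F6 | step 3 | (2S)-9-bromo-7-methoxy-2-phenyl-1-oxaspiro[4.5]deca-7,9-dien-6-one | COC1=CC(Br)=CC2(CC[C@@H](c3ccccc3)O2)C1=O
F7 | step 3 | (S)-5-bromo-7-methoxy-2-phenylchroman-8-ol | COc1cc(Br)c2c(c1O)O[C@H](c1ccccc1)CC2
F8 | step 15 | 4,5-O-(di-tert-butylsilylene) derivative of diol 18 | COc1cc2c3c(c1OC)O[C@H](c1ccccc1)C[C@H]3O[Si](C(C)(C)C)(C(C)(C)C)O2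
F9 | step 15 | silylene analogue of tertiary alcohol 22 | COC1=CC(=O)C2=C(O[C@H](c3ccccc3)C=C2)[C@]1(O)c1c(OC)c(OC)c2O[C@H](c3ccccc3)C[C@H]3O[Si](C(C)(C)C)(C(C)(C)C)Oc1c23
F10 | step 15 | silylene analogue of methyl ether 23 | COC1=CC(=O)C2=C(O[C@H](c3ccccc3)C=C2)[C@]1(OC)c1c(OC)c(OC)c2O[C@H](c3ccccc3)C[C@H]3O[Si](C(C)(C)C)(C(C)(C)C)Oc1c23
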